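**Retrosynthetic overview**

- The strategy rests on the all-E chain: its twelve-carbon pentaene core C11–C11' (with methyls C20 and C20') is C2-symmetric and is bounded by the sp2–sp2 single bonds C10–C11 and C10'–C11'. The chain carries two different ε-rings, ring A (C1–C6, 3S-OH trans to the C6 side chain, 6S) and ring B (C1'–C6', 6'S).
- Cutting C10'–C11' (Stille) and C10–C11 (Suzuki–Miyaura) gives a C11'-stannyl/C11-boryl pentaene linchpin and two C14 dienyl iodides, joined in one flask.
- Both iodides come from one resolved (S)-α-ionone: methyl ketone to enyne, then zirconium-catalysed methylalumination and iodination. Ring A is hydroxylated beforehand by allylic oxidation at C3 and CBS reduction.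
- The linchpin comes from the C10 dialdehyde by two successive chromium-mediated olefinations, boron first and tin second.
- No ring is formed anywhere in the route: both six-membered rings are taken intact from α-ionone.

Key step: step 15

Remark: carotenoid numbering is used (ring A unprimed, ring B primed); the target is read as all-E (3S,6S,6'S)-ε,ε-caroten-3-ol, α-ionone is assumed to resolve on a polysaccharide chiral phase with the (S)-antipode assigned by its sign of rotation, and all polyenes are handled under argon in dim light.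

**Route**

Step 1
Reactants: 1 racemic α-ionone
Product: 2 (S)-α-ionone
Conditions: preparative SFC, amylose tris(3,5-dimethylphenylcarbamate) phase, CO2/i-PrOH, 35 °C; collect the (S)-enantiomer
Reagents that add atoms: none
Why: Resolution by preparative chromatography on a chiral stationary phase selects the (S)-antipode under neutral conditions that cannot epimerise the doubly allylic C6–H; no stereocentre is made, and this one centre later becomes C6 and C6' of the target.

Step 2
Reactants: 2 (S)-α-ionone
Product: 4 (6S)-6-[(1E)-but-1-en-3-yn-1-yl]-1,5,5-trimethylcyclohex-1-ene, via dienyl diethyl phosphate 3 (not isolated)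
Conditions: LDA (LiN(i-Pr)2, 1.1 equiv), THF, −78 °C; ClP(O)(OEt)2, −78 °C to rt; then LDA (2.3 equiv), −78 °C to rt; aq NH4Cl
Reagents that add atoms: diethyl chlorophosphate, CCOP(=O)(Cl)OCC (its atoms are in 3 only)
Why: Kinetic deprotonation of the methyl group, O-phosphorylation and LDA-induced β-elimination (conversion of a methyl ketone into a terminal alkyne through its enol phosphate) should give the conjugated enyne, whose acetylide form disfavours a second deprotonation at C6.

Step 3
Reactants: 4 (S)-enyne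
Product: 6 (6S)-6-[(1E,3E)-4-iodo-3-methylbuta-1,3-dien-1-yl]-1,5,5-trimethylcyclohex-1-ene, via alkenyldimethylalane 5 (not isolated)
Conditions: Me3Al (2.5 equiv), Cp2ZrCl2 (0.3 equiv), CH2Cl2, 0 °C to rt; then I2, THF, −30 to 0 °C
Reagents that add atoms: trimethylaluminium, C[Al](C)C; iodine, II
Why: Zirconium-catalysed methylalumination (Negishi carboalumination) adds Me–Al syn across the terminal alkyne with methyl on the internal carbon C9, and iodinolysis of the C10–Al bond with retention should give the (E)-iodide in a non-basic medium that leaves C6' untouched.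

Step 4
Reactants: 2 (S)-α-ionone
Product: 7 2-methyl-2-{(E)-2-[(1S)-2,6,6-trimethylcyclohex-2-en-1-yl]ethenyl}-1,3-dioxolane
Conditions: TMSOCH2CH2OTMS (1.5 equiv), TMSOTf (5 mol%), CH2Cl2, −78 to −20 °C; pyridine quench
Reagents that add atoms: 1,2-bis(trimethylsilyloxy)ethane, C[Si](C)(C)OCCO[Si](C)(C)C
Why: Acetalisation with the bis-silyl ether under TMSOTf catalysis (Noyori conditions) is aprotic and cold, so the dioxolane should form without migration of the ring or side-chain double bond and without loss of configuration at C6.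

Step 5
Reactants: 7 (S)-α-ionone ethylene ketal
Product: 8 (4S)-3,5,5-trimethyl-4-[(E)-2-(2-methyl-1,3-dioxolan-2-yl)ethenyl]cyclohex-2-en-1-one
Conditions: t-BuOOH (in decane, 5 equiv), Rh2(cap)4 (dirhodium tetrakis(caprolactamate), 1 mol%), K2CO3 (0.5 equiv, solid), CH2Cl2, rt
Reagents that add atoms: tert-butyl hydroperoxide, CC(C)(C)OO
Why: Dirhodium-catalysed radical allylic oxidation with t-BuOOH should convert the only unhindered allylic methylene, C3, into the enone carbonyl, because the tertiary C6–H is shielded by the gem-dimethyl group and the C5 methyl and the ketal masks the side-chain carbonyl.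

Step 6
Reactants: 8 (S)-3-oxo-α-ionone ethylene ketal
Product: 9 (1S,4S)-3,5,5-trimethyl-4-[(E)-2-(2-methyl-1,3-dioxolan-2-yl)ethenyl]cyclohex-2-en-1-ol
Conditions: (R)-2-methyl-CBS-oxazaborolidine (0.5 equiv), catecholborane (1.8 equiv), toluene, −78 °C; aq NaOH work-up; chromatography
Reagents that add atoms: none
Why: In the Corey–Bakshi–Shibata reduction the (R)-oxazaborolidine should bind the ring ketone with the alkenyl branch C4 as the large group and the methylene C2 as the small group and deliver hydride to the face that sets C3 as S, trans to the C6 side chain; any cis isomer is a separable diastereomer.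

Step 7
Reactants: 9 (3S,6S)-3-hydroxy-α-ionone ethylene ketal
Product: 10 tert-butyldimethylsilyl ether of 9
Conditions: TBSCl, imidazole, DMF, rt
Reagents that add atoms: tert-butyldimethylsilyl chloride, CC(C)(C)[Si](C)(C)Cl
Why: Standard silylation of a secondary alcohol protects the C3 hydroxyl, which would otherwise be phosphorylated in step 9 and is prone to allylic ionisation under acid.

Step 8
Reactants: 10 silyl ether ketal
Product: 11 (3E)-4-[(1S,4S)-4-(tert-butyldimethylsilyloxy)-2,6,6-trimethylcyclohex-2-en-1-yl]but-3-en-2-one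
Conditions: PPTS (cat.), acetone/H2O (10:1), rt to 40 °C
Reagents that add atoms: water, O
Why: Mild acid-catalysed acetal hydrolysis should free the methyl ketone from the labile allylic dioxolane, while the TBS ether and the ring alkene are stable to pyridinium tosylate.

Step 9
Reactants: 11 silyloxy ketone
Product: 13 tert-butyl{[(1S,4S)-4-[(1E)-but-1-en-3-yn-1-yl]-3,5,5-trimethylcyclohex-2-en-1-yl]oxy}dimethylsilane, via dienyl diethyl phosphate 12 (not isolated)
Conditions: LDA (1.1 equiv), THF, −78 °C; ClP(O)(OEt)2, −78 °C to rt; then LDA (2.3 equiv), −78 °C to rt; aq NH4Cl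
Reagents that add atoms: diethyl chlorophosphate, CCOP(=O)(Cl)OCC (its atoms are in 12 only)
Why: The same enol phosphate elimination as in step 2 should turn the methyl ketone into the terminal enyne, with the silyl ether at C3 inert to the amide base.

Step 10
Reactants: 13 silyloxy enyne
Product: 15 tert-butyl{[(1S,4S)-4-[(1E,3E)-4-iodo-3-methylbuta-1,3-dien-1-yl]-3,5,5-trimethylcyclohex-2-en-1-yl]oxy}dimethylsilane, via alkenyldimethylalane 14 (not isolated)
Conditions: Me3Al (2.5 equiv), Cp2ZrCl2 (0.3 equiv), CH2Cl2, 0 °C to rt; then I2, THF, −30 to 0 °C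
Reagents that add atoms: trimethylaluminium, C[Al](C)C; iodine, II
Why: Negishi carboalumination followed by iodinolysis with retention should give the (E)-C9=C10 iodide as in step 3, since silyl ethers are tolerated by the Me3Al/zirconocene system.

Step 11
Reactants: 15 silyloxy dienyl iodide
Product: 16 (1S,4S)-4-[(1E,3E)-4-iodo-3-methylbuta-1,3-dien-1-yl]-3,5,5-trimethylcyclohex-2-en-1-ol
Conditions: n-Bu4NF, THF, 0 °C to rt
Reagents that add atoms: none
Why: Fluoride-mediated desilylation should free the C3 hydroxyl under non-acidic conditions; the alkenyl iodide has no β-hydrogen on C9 and so cannot eliminate.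

Step 12
Reactants: 17 tributyltin chloride; 18 dibromomethane
Product: 19 tributyl(dibromomethyl)stannane
Conditions: 18, LDA, THF, −95 °C; then 17, −95 to −60 °C
Reagents that add atoms: none
Why: Deprotonation of dibromomethane gives the carbenoid LiCHBr2, which is stable at this temperature and should be trapped by nucleophilic substitution at tin.

Step 13
Reactants: 20 (2E,4E,6E)-2,7-dimethylocta-2,4,6-trienedial (3 equiv); 21 2-(dichloromethyl)-4,4,5,5-tetramethyl-1,3,2-dioxaborolane (1 equiv)
Product: 22 (2E,4E,6E,8E)-2,7-dimethyl-9-(4,4,5,5-tetramethyl-1,3,2-dioxaborolan-2-yl)nona-2,4,6,8-tetraenal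
Conditions: CrCl2 (6 equiv), LiI (3 equiv), THF, rt, dark; chromatography with recovery of 20
Reagents that add atoms: none
Why: The Takai–Utimoto olefination with the geminal dichromium reagent from 21 should give the (E)-alkenylboronate, and mono-olefination is favoured by the excess of dialdehyde and by the lower electrophilicity of the remaining aldehyde once the second acceptor group is gone.

Step 14
Reactants: 22 boryl tetraenal; 19 tributyl(dibromomethyl)stannane
Product: 23 tributyl[(1E,3E,5E,7E,9E)-3,8-dimethyl-10-(4,4,5,5-tetramethyl-1,3,2-dioxaborolan-2-yl)deca-1,3,5,7,9-pentaen-1-yl]stannane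
Conditions: 19 (2 equiv), CrCl2 (10 equiv), LiI (4 equiv), THF–DMF, rt, dark; Et3N-deactivated alumina
Reagents that add atoms: none
Why: The Takai-type olefination with the gem-dihalomethylstannane and divalent chromium should convert the remaining aldehyde into the (E)-alkenylstannane, the pinacol boronate being inert to the chromium reagent.

Step 15
Reactants: 23 stannyl–boryl pentaene; 6 (S)-C14 dienyl iodide; 16 (3S,6S)-hydroxy C14 dienyl iodide
Product: 25 (3S,6S,6'S)-ε,ε-caroten-3-ol, via heptaenyl boronate 24 (not isolated)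
Conditions: 6 (1.0 equiv), 23 (1.05 equiv), Pd2(dba)3·CHCl3 (5 mol%), AsPh3 (40 mol%), degassed THF–NMP, 40 °C, dark; then 16 (1.2 equiv), Pd(PPh3)4 (5 mol%), aq K3PO4 (3 equiv), 40 °C; aq KF work-up, deactivated alumina, crystallisation (brief warming in heptane to relax any Z isomer)
Reagents that add atoms: none
Why: Zerovalent palladium inserts into the C10'–I bond of 6 with retention, the alkenyl–SnBu3 terminus C11' of 23 transmetalates under neutral, base-free conditions and reductive elimination forms C10'–C11' to give 24; a neutral pinacol boronate cannot transmetalate without hydroxide or phosphate, so the C11–B end stays silent until 6 is consumed. Adding 16 and aqueous K3PO4 then opens the Suzuki–Miyaura cycle (oxidative addition into C10–I, transmetalation through a Pd–OH or borate species, reductive elimination) and forms C10–C11. The closest known reaction type is the chemoselective Stille-then-Suzuki coupling of tin/boron bifunctional alkenes and dienes with alkenyl iodides. No ring closes and no stereocentre is created: C3, C6 and C6' come in with 16 and 6, and phosphate at 40 °C should not deprotonate the doubly allylic C6–H and C6'–H or shift the ring alkenes. The selectivity needed is tin before boron, which puts exactly one ring of each kind on every chain and is secured by withholding base in the first stage; because the pentaene core is C2-symmetric it does not matter which terminus meets which ring. Both couplings are stereoretentive, so the E geometry of the three pieces should be carried into the all-E nonaene.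

**Compound list**

1 | racemic α-ionone, (3E)-4-(2,6,6-trimethylcyclohex-2-en-1-yl)but-3-en-2-one | CC(=O)/C=C/C1C(C)=CCCC1(C)C | starting material
2 | (S)-α-ionone, (3E)-4-[(1S)-2,6,6-trimethylcyclohex-2-en-1-yl]but-3-en-2-one | CC(=O)/C=C/[C@@H]1C(C)=CCCC1(C)C | intermediate
3 | diethyl (3E)-4-[(1S)-2,6,6-trimethylcyclohex-2-en-1-yl]buta-1,3-dien-2-yl phosphate (formed in the flask) | C=C(OP(=O)(OCC)OCC)/C=C/[C@@H]1C(C)=CCCC1(C)C | intermediate
4 | (6S)-6-[(1E)-but-1-en-3-yn-1-yl]-1,5,5-trimethylcyclohex-1-ene | C#C/C=C/[C@@H]1C(C)=CCCC1(C)C | intermediate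
5 | dimethyl{(1E,3E)-2-methyl-4-[(1S)-2,6,6-trimethylcyclohex-2-en-1-yl]buta-1,3-dien-1-yl}alane (formed in the flask) | CC1=CCCC(C)(C)[C@@H]1/C=C/C(C)=C/[Al](C)C | intermediate
6 | (6S)-6-[(1E,3E)-4-iodo-3-methylbuta-1,3-dien-1-yl]-1,5,5-trimethylcyclohex-1-ene | CC1=CCCC(C)(C)[C@@H]1/C=C/C(C)=C/I | intermediate
7 | 2-methyl-2-{(E)-2-[(1S)-2,6,6-trimethylcyclohex-2-en-1-yl]ethenyl}-1,3-dioxolane | CC1(OCCO1)/C=C/[C@@H]2C(C)=CCCC2(C)C | intermediate
8 | (4S)-3,5,5-trimethyl-4-[(E)-2-(2-methyl-1,3-dioxolan-2-yl)ethenyl]cyclohex-2-en-1-one | CC1(OCCO1)/C=C/[C@@H]2C(C)=CC(=O)CC2(C)C | intermediate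
9 | (1S,4S)-3,5,5-trimethyl-4-[(E)-2-(2-methyl-1,3-dioxolan-2-yl)ethenyl]cyclohex-2-en-1-ol (OH trans to side chain) | CC1(OCCO1)/C=C/[C@@H]2C(C)=C[C@@H](O)CC2(C)C | intermediate
10 | tert-butyldimethylsilyl ether of 9 | CC1(OCCO1)/C=C/[C@@H]2C(C)=C[C@@H](O[Si](C)(C)C(C)(C)C)CC2(C)C | intermediate
11 | (3E)-4-[(1S,4S)-4-(tert-butyldimethylsilyloxy)-2,6,6-trimethylcyclohex-2-en-1-yl]but-3-en-2-one | CC(=O)/C=C/[C@@H]1C(C)=C[C@@H](O[Si](C)(C)C(C)(C)C)CC1(C)C | intermediate
12 | diethyl (3E)-4-[(1S,4S)-4-(tert-butyldimethylsilyloxy)-2,6,6-trimethylcyclohex-2-en-1-yl]buta-1,3-dien-2-yl phosphate (formed in the flask) | C=C(OP(=O)(OCC)OCC)/C=C/[C@@H]1C(C)=C[C@@H](O[Si](C)(C)C(C)(C)C)CC1(C)C | intermediate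
13 | tert-butyl{[(1S,4S)-4-[(1E)-but-1-en-3-yn-1-yl]-3,5,5-trimethylcyclohex-2-en-1-yl]oxy}dimethylsilane | C#C/C=C/[C@@H]1C(C)=C[C@@H](O[Si](C)(C)C(C)(C)C)CC1(C)C | intermediate
14 | alkenyldimethylalane from 13 (formed in the flask) | C[Al](C)/C=C(C)/C=C/[C@@H]1C(C)=C[C@@H](O[Si](C)(C)C(C)(C)C)CC1(C)C | intermediate
15 | tert-butyl{[(1S,4S)-4-[(1E,3E)-4-iodo-3-methylbuta-1,3-dien-1-yl]-3,5,5-trimethylcyclohex-2-en-1-yl]oxy}dimethylsilane | I/C=C(C)/C=C/[C@@H]1C(C)=C[C@@H](O[Si](C)(C)C(C)(C)C)CC1(C)C | intermediate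
16 | (1S,4S)-4-[(1E,3E)-4-iodo-3-methylbuta-1,3-dien-1-yl]-3,5,5-trimethylcyclohex-2-en-1-ol | I/C=C(C)/C=C/[C@@H]1C(C)=C[C@@H](O)CC1(C)C | intermediate
17 | tributyltin chloride | CCCC[Sn](Cl)(CCCC)CCCC | starting material
18 | dibromomethane | BrCBr | starting material
19 | tributyl(dibromomethyl)stannane | CCCC[Sn](CCCC)(CCCC)C(Br)Br | intermediate
20 | (2E,4E,6E)-2,7-dimethylocta-2,4,6-trienedial | O=C/C(C)=C/C=C/C=C(C)/C=O | starting material
21 | 2-(dichloromethyl)-4,4,5,5-tetramethyl-1,3,2-dioxaborolane | ClC(Cl)B1OC(C)(C)C(C)(C)O1 | starting material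
22 | (2E,4E,6E,8E)-2,7-dimethyl-9-(4,4,5,5-tetramethyl-1,3,2-dioxaborolan-2-yl)nona-2,4,6,8-tetraenal | O=C/C(C)=C/C=C/C=C(C)/C=C/B1OC(C)(C)C(C)(C)O1 | intermediate
23 | tributyl[(1E,3E,5E,7E,9E)-3,8-dimethyl-10-(4,4,5,5-tetramethyl-1,3,2-dioxaborolan-2-yl)deca-1,3,5,7,9-pentaen-1-yl]stannane | CCCC[Sn](CCCC)(CCCC)/C=C/C(C)=C/C=C/C=C(C)/C=C/B1OC(C)(C)C(C)(C)O1 | intermediate
24 | 2-{(1E,3E,5E,7E,9E,11E,13E)-3,8,12-trimethyl-14-[(1S)-2,6,6-trimethylcyclohex-2-en-1-yl]tetradeca-1,3,5,7,9,11,13-heptaen-1-yl}-4,4,5,5-tetramethyl-1,3,2-dioxaborolane (formed in the flask) | CC1=CCCC(C)(C)[C@@H]1/C=C/C(C)=C/C=C/C(C)=C/C=C/C=C(C)/C=C/B2OC(C)(C)C(C)(C)O2 | intermediate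
25 | (3S,6S,6'S)-ε,ε-caroten-3-ol, all-E | CC1=CCCC(C)(C)[C@@H]1/C=C/C(C)=C/C=C/C(C)=C/C=C/C=C(C)/C=C/C=C(C)/C=C/[C@@H]1C(C)=C[C@@H](O)CC1(C)C | target

**Step count**

Total: 15 steps. Longest linear sequence: 10 steps (1, 4, 5, 6, 7, 8, 9, 10, 11, 15).

**Steps most likely to fail**

Step 15. The tin and boron termini may not be fully differentiated in one flask, or the bifunctional pentaene may lose a metal by protonolysis or homocouple, which would put the two symmetric carotenoids beside the target. The fallback takes boron out of the Stille flask and sets out from 6, 20 and 19. Dialdehyde 20 is olefinated once with 19, CrCl2 and LiI to the stannyl aldehyde (2E,4E,6E,8E)-2,7-dimethyl-9-(tributylstannyl)nona-2,4,6,8-tetraenal F1. Stille coupling of F1 with 6 (Pd2(dba)3·CHCl3, AsPh3) gives the C25 aldehyde (2E,4E,6E,8E,10E,12E)-2,7,11-trimethyl-13-[(1S)-2,6,6-trimethylcyclohex-2-en-1-yl]trideca-2,4,6,8,10,12-hexaenal F2. Its aldehyde is converted into the (E)-alkenylboronate with 21, CrCl2 and LiI, which comes back to the route at 24, now isolated and purified. The Suzuki–Miyaura half of step 15 with 16 then gives 25.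

Step 9 (the same hazard applies to step 2). Excess LDA during the elimination may deprotonate the doubly allylic C6–H, which would erode configuration at C6 or move the ring double bond into conjugation. The fallback avoids amide base at room temperature and sets out from 11. Boron-Wittig olefination with lithiated bis(pinacolboryl)methane (CH2(Bpin)2, lithium tetramethylpiperidide, THF, −78 °C) should give the (E)-dienylboronate tert-butyldimethyl{[(1S,4S)-3,5,5-trimethyl-4-[(1E,3E)-3-methyl-4-(4,4,5,5-tetramethyl-1,3,2-dioxaborolan-2-yl)buta-1,3-dien-1-yl]cyclohex-2-en-1-yl]oxy}silane F3, with any Z isomer removed by chromatography. Iododeboronation with retention (aq NaOH, then I2, THF, 0 °C) comes back to the route at 15. The same two operations would carry 2 to 6.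

Step 6. Catalyst control may be opposed by the facial bias of the ring, whose pseudo-axial C1 methyl and neopentyl-type C2 flank the carbonyl, so that hydride is delivered mainly to the wrong face. The fallback sets out from 8. Luche reduction (NaBH4, CeCl3·7H2O, MeOH, −78 °C) is followed by isolation of the cis alcohol (1R,4S)-3,5,5-trimethyl-4-[(E)-2-(2-methyl-1,3-dioxolan-2-yl)ethenyl]cyclohex-2-en-1-ol F4. Mitsunobu inversion (4-nitrobenzoic acid, PPh3, diisopropyl azodicarboxylate, THF, 0 °C) gives the trans ester (1S,4S)-3,5,5-trimethyl-4-[(E)-2-(2-methyl-1,3-dioxolan-2-yl)ethenyl]cyclohex-2-en-1-yl 4-nitrobenzoate F5. Methanolysis (K2CO3, MeOH) comes back to the route at 9.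

**Further compounds**

F1 | step 15 | (2E,4E,6E,8E)-2,7-dimethyl-9-(tributylstannyl)nona-2,4,6,8-tetraenal | O=C/C(C)=C/C=C/C=C(C)/C=C/[Sn](CCCC)(CCCC)CCCC
F2 | step 15 | (2E,4E,6E,8E,10E,12E)-2,7,11-trimethyl-13-[(1S)-2,6,6-trimethylcyclohex-2-en-1-yl]trideca-2,4,6,8,10,12-hexaenal | CC1=CCCC(C)(C)[C@@H]1/C=C/C(C)=C/C=C/C(C)=C/C=C/C=C(C)/C=O
F3 | step 9 | tert-butyldimethyl{[(1S,4S)-3,5,5-trimethyl-4-[(1E,3E)-3-methyl-4-(4,4,5,5-tetramethyl-1,3,2-dioxaborolan-2-yl)buta-1,3-dien-1-yl]cyclohex-2-en-1-yl]oxy}silane | CC1(C)OB(OC1(C)C)/C=C(C)/C=C/[C@@H]2C(C)=C[C@@H](O[Si](C)(C)C(C)(C)C)CC2(C)C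
F4 | step 6 | (1R,4S)-3,5,5-trimethyl-4-[(E)-2-(2-methyl-1,3-dioxolan-2-yl)ethenyl]cyclohex-2-en-1-ol | CC1(OCCO1)/C=C/[C@@H]2C(C)=C[C@H](O)CC2(C)C
F5 | step 6 | (1S,4S)-3,5,5-trimethyl-4-[(E)-2-(2-methyl-1,3-dioxolan-2-yl)ethenyl]cyclohex-2-en-1-yl 4-nitrobenzoate | CC1(OCCO1)/C=C/[C@@H]2C(C)=C[C@@H](OC(=O)c3ccc(cc3)[N+](=O)[O-])CC2(C)C
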